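The dioxin ring is not closed by a second aryl ether coupling but by C–H etherification of ring B. Ring B (outer benzo ring of the dioxin) hides a hydroquinone: its carbon B1 (ether to ring A) is para to B4 (OH). A B1 phenol/B4 methyl ether is oxidised to the p-quinone monoketal, and the ring C phenol at C6, held by the existing B6–O–C1 ether, adds to the β-carbon B5 (6-endo oxa-Michael); loss of methanol rearomatises. One operation forms the B5–O bond with fixed regiochemistry and leaves B1 (free OH) and B4 (OMe) differentiated. The precursor is a 2-silyloxyphenyl aryl ether made by SNAr from 2-fluoro-4,6-dimethoxybenzaldehyde, the source of rings B and D alike.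

Key step: step 6

Remark on stereochemistry: the target has no stereocentre and no configurationally stable axis, and its SMILES carries no stereodescriptor; it is achiral, so the constitution alone defines the compound.

Atom labels: rings A and E are the terminal 3,5-dihydroxyphenyl groups. Ring B: B1 (O–ring A), B2 (OH), B3 (H), B4 (OH), B5 and B6 (dioxin carbons, B6 next to B1). Ring C: C1 (dioxin O to B6), C2 (OH), C3 (H), C4 (furan O), C5 (furan C), C6 (dioxin O to B5). Ring D: D1 (furan O), D2 (O–ring E), D3 (OH), D4 (H), D5 (OH), D6 (bonded to C5).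

Step 1
Reactants: 1 5-hydroxyvanillin (3,4-dihydroxy-5-methoxybenzaldehyde)
Product: 2 2-bromo-3,4-dihydroxy-5-methoxybenzaldehyde
Conditions: Br2 (1.05 equiv), NaOAc, AcOH, 15 °C to rt
Reagents that add atoms: bromine, BrBr
Why: Electrophilic aromatic bromination; as in the conversion of isovanillin into 2-bromoisovanillin, the halogen should enter C-2, ortho to the 3-OH and para to the 5-OMe group, which is the future C5 next to the future dioxin oxygen on C6.

Step 2
Reactants: 2 2-bromo-3,4-dihydroxy-5-methoxybenzaldehyde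
Product: 3 3-bromo-4-(1,3-dioxolan-2-yl)-6-methoxybenzene-1,2-diol
Conditions: ethylene glycol, TsOH (cat.), toluene, reflux, Dean–Stark
Reagents that add atoms: ethylene glycol, OCCO
Why: Acid-catalysed acetalization; it switches off the formyl group, so that the bromine-flanked OH (future C6–O) and no longer the OH para to the aldehyde is the more acidic catechol oxygen, and it leaves a single aldehyde for step 5.

Step 3
Reactants: 3 3-bromo-4-(1,3-dioxolan-2-yl)-6-methoxybenzene-1,2-diol; 4 2-fluoro-4,6-dimethoxybenzaldehyde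
Product: 5 2-[3-bromo-4-(1,3-dioxolan-2-yl)-2-hydroxy-6-methoxyphenoxy]-4,6-dimethoxybenzaldehyde
Conditions: 4 (1.0 equiv), K2CO3 (2 equiv), DMSO, 100 °C, argon
Reagents that add atoms: none
Why: Nucleophilic aromatic substitution (addition–elimination through a Meisenheimer complex stabilised by the ortho-formyl group); the two catechol mono-ethers should interconvert by Smiles rearrangement, and the equilibrium should lie on the ether at the oxygen next to OMe (C1–O), because the phenoxide that stays free is then the ortho-bromo one at C6.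

Step 4
Reactants: 5 2-[3-bromo-4-(1,3-dioxolan-2-yl)-2-hydroxy-6-methoxyphenoxy]-4,6-dimethoxybenzaldehyde
Product: 6 2-[3-bromo-4-(1,3-dioxolan-2-yl)-6-methoxy-2-(triisopropylsilyloxy)phenoxy]-4,6-dimethoxybenzaldehyde
Conditions: TIPSCl, imidazole, DMAP (cat.), DMF, 50 °C
Reagents that add atoms: chlorotriisopropylsilane, CC(C)[Si](Cl)(C(C)C)C(C)C
Why: Silylation of the only free phenol; the silyl ether keeps this oxygen from attacking ring B during the oxidation of step 6 and is the latent nucleophile that fluoride releases there.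

Step 5
Reactants: 6 2-[3-bromo-4-(1,3-dioxolan-2-yl)-6-methoxy-2-(triisopropylsilyloxy)phenoxy]-4,6-dimethoxybenzaldehyde
Product: 8 2-[3-bromo-4-(1,3-dioxolan-2-yl)-6-methoxy-2-(triisopropylsilyloxy)phenoxy]-4,6-dimethoxyphenol, via aryl formate 7 (not isolated)
Conditions: mCPBA (1.1 equiv), CH2Cl2, 0 °C to rt; then Et3N (cat.), MeOH, rt
Reagents that add atoms: 3-chloroperbenzoic acid, OOC(=O)c1cccc(Cl)c1
Why: Baeyer–Villiger (Dakin-type) oxidation, in which the 2,4,6-trioxygenated aryl group migrates in the Criegee adduct to give the aryl formate that methanol then cleaves; the only other aldehyde is masked as the dioxolane.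

Step 6
Reactants: 8 2-[3-bromo-4-(1,3-dioxolan-2-yl)-6-methoxy-2-(triisopropylsilyloxy)phenoxy]-4,6-dimethoxyphenol
Product: 13 9-bromo-4-hydroxy-1,3,6-trimethoxydibenzo[b,e][1,4]dioxine-8-carbaldehyde, via quinone monoketal silyl ether 9 (not isolated), via quinone monoketal phenol 10 (not isolated), via oxa-Michael adduct 11 (not isolated), via dioxin acetal 12 (not isolated)
Conditions: PhI(OAc)2 (1.05 equiv), MeOH, 0 °C; evaporate; TBAF, THF, 0 °C to rt; TsOH (dry), CH2Cl2, rt; then 1 M HCl, THF, rt
Reagents that add atoms: methanol, CO; water, O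
Why: Proposed new method: PhI(OAc)2 oxidises the only free phenol (B1–OH, para to the B4 methoxy group) via its aryloxy-λ3-iodane, methanol adds at B4, and the 4,4-dimethoxycyclohexadienone 9 results, a standard oxidative dearomatisation; the ring C oxygen is still silylated at this point, so it cannot attack the phenoxenium-type intermediate at B6. Fluoride then frees phenoxide 10, which adds to the enone β-carbon B5 in a 6-endo-trig oxa-Michael closure (adduct 11); dry acid ionises the ketal at B4, loss of the B5 proton and enolisation at B6 expel methanol and restore aromaticity (12), and aqueous acid unmasks the aldehyde (13). The closest known reaction type is the conjugate addition of thiols, amines, halide or alkoxide to p-quinone monoketals with acid-induced loss of methanol to 3-substituted 4-methoxyphenols, together with intramolecular oxa-Michael additions to cyclohexadienones; closure of a dibenzodioxin by a phenoxide in this way is not documented. Site selectivity comes from the tether, which lets the C6 oxygen reach only B5 (B3 lies on the far side, and attack at the carbonyl carbon B1 is reversible), helped by the aryloxy group on B6 being a weaker donor than the methoxy group on B2. The two sp3 centres of 11 are transient and disappear on aromatisation, so no stereocentre is set. Because the ketal carbon keeps one methoxy group, B4 leaves the step as OMe and B1 as the free hindered phenol, which is the differentiation that the ring A ether of step 7 needs.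

Step 7
Reactants: 13 9-bromo-4-hydroxy-1,3,6-trimethoxydibenzo[b,e][1,4]dioxine-8-carbaldehyde; 14 3,5-dimethoxyphenylboronic acid
Product: 15 9-bromo-4-(3,5-dimethoxyphenoxy)-1,3,6-trimethoxydibenzo[b,e][1,4]dioxine-8-carbaldehyde
Conditions: Cu(OAc)2 (20 mol %), pyridine, 4 Å MS, CH2Cl2, O2 (balloon), rt
Reagents that add atoms: none
Why: Chan–Evans–Lam oxidative O-arylation (transmetalation to copper, then C–O reductive elimination), which runs at room temperature, accepts 2,6-disubstituted phenols and should leave the aryl bromide and the aldehyde untouched.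

Step 8
Reactants: 15 9-bromo-4-(3,5-dimethoxyphenoxy)-1,3,6-trimethoxydibenzo[b,e][1,4]dioxine-8-carbaldehyde
Product: 17 9-bromo-4-(3,5-dimethoxyphenoxy)-1,3,6-trimethoxydibenzo[b,e][1,4]dioxin-8-ol, via aryl formate 16 (not isolated)
Conditions: mCPBA, CH2Cl2, rt; then K2CO3 (cat.), MeOH, rt
Reagents that add atoms: 3-chloroperbenzoic acid, OOC(=O)c1cccc(Cl)c1
Why: Baeyer–Villiger oxidation of a 2-bromo-3,4,5-trioxygenated benzaldehyde, where the para-aryloxy oxygen supports aryl migration, followed by methanolysis of the formate; this turns the formyl-bearing carbon into the future furan oxygen site C4–OH.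

Step 9
Reactants: 17 9-bromo-4-(3,5-dimethoxyphenoxy)-1,3,6-trimethoxydibenzo[b,e][1,4]dioxin-8-ol; 4 2-fluoro-4,6-dimethoxybenzaldehyde
Product: 18 2-{[9-bromo-4-(3,5-dimethoxyphenoxy)-1,3,6-trimethoxydibenzo[b,e][1,4]dioxin-8-yl]oxy}-4,6-dimethoxybenzaldehyde
Conditions: K2CO3, DMSO, 100 °C, argon
Reagents that add atoms: none
Why: SNAr of the single phenoxide on the ortho-formyl-activated fluoride; this phenoxide has no neighbouring aryl ether oxygen, so no Smiles pathway can move the new aryl group.

Step 10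
Reactants: 18 2-{[9-bromo-4-(3,5-dimethoxyphenoxy)-1,3,6-trimethoxydibenzo[b,e][1,4]dioxin-8-yl]oxy}-4,6-dimethoxybenzaldehyde
Product: 19 4-(3,5-dimethoxyphenoxy)-1,3,6,10,12-pentamethoxy[1]benzofuro[3,2-a]oxanthrene-9-carbaldehyde (the target skeleton with CHO at D2 in place of the ring E ether and all hydroxyls as methyl ethers)
Conditions: Pd(OAc)2 (5 mol %), PCy3·HBF4 (10 mol %), PivOH (30 mol %), K2CO3 (2 equiv), DMA, 130 °C
Reagents that add atoms: none
Why: Palladium-catalysed intramolecular direct arylation (oxidative addition into C5–Br, concerted metalation–deprotonation on ring D, reductive elimination); the only C–H that the aryl–palladium can reach through a five-membered ring is D6–H, since the other ortho position of D1 carries the formyl group.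

Step 11
Reactants: 19 4-(3,5-dimethoxyphenoxy)-1,3,6,10,12-pentamethoxy[1]benzofuro[3,2-a]oxanthrene-9-carbaldehyde
Product: 21 4-(3,5-dimethoxyphenoxy)-1,3,6,10,12-pentamethoxy[1]benzofuro[3,2-a]oxanthren-9-ol, via aryl formate 20 (not isolated)
Conditions: mCPBA (1.1 equiv), CH2Cl2, 0 °C; then K2CO3 (cat.), MeOH, rt
Reagents that add atoms: 3-chloroperbenzoic acid, OOC(=O)c1cccc(Cl)c1
Why: Baeyer–Villiger oxidation of the 2,4,6-trioxygenated aldehyde and methanolysis of the formate, which unveils the hindered D2 phenol while D5 stays a methyl ether.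

Step 12
Reactants: 21 4-(3,5-dimethoxyphenoxy)-1,3,6,10,12-pentamethoxy[1]benzofuro[3,2-a]oxanthren-9-ol; 14 3,5-dimethoxyphenylboronic acid
Product: 22 4,9-bis(3,5-dimethoxyphenoxy)-1,3,6,10,12-pentamethoxy[1]benzofuro[3,2-a]oxanthrene (nona-O-methylphlorofucofuroeckol A)
Conditions: Cu(OAc)2 (20 mol %), pyridine, 4 Å MS, CH2Cl2, O2 (balloon), rt
Reagents that add atoms: none
Why: Chan–Evans–Lam O-arylation of the second 2,6-dioxygenated phenol, the same reaction type as in step 7.

Step 13
Reactants: 22 nona-O-methylphlorofucofuroeckol A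
Product: 23 phlorofucofuroeckol A
Conditions: BBr3 (excess), CH2Cl2, −78 °C to rt; then MeOH, H2O
Reagents that add atoms: none
Why: Lewis-acid ether cleavage, in which bromide attacks the methyl carbon of each boron-complexed ArO–Me group (SN2), so that the nine methyl ethers should fall while the five diaryl ether bonds, which offer no sp3 carbon, stay.

Compound list
1 | 5-hydroxyvanillin (3,4-dihydroxy-5-methoxybenzaldehyde) | COc1cc(C=O)cc(O)c1O | starting material
2 | 2-bromo-3,4-dihydroxy-5-methoxybenzaldehyde | COc1cc(C=O)c(Br)c(O)c1O | intermediate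
3 | 3-bromo-4-(1,3-dioxolan-2-yl)-6-methoxybenzene-1,2-diol | COc1cc(C2OCCO2)c(Br)c(O)c1O | intermediate
4 | 2-fluoro-4,6-dimethoxybenzaldehyde | COc1cc(F)c(C=O)c(OC)c1 | starting material
5 | 2-[3-bromo-4-(1,3-dioxolan-2-yl)-2-hydroxy-6-methoxyphenoxy]-4,6-dimethoxybenzaldehyde | COc1cc(C2OCCO2)c(Br)c(O)c1Oc1cc(OC)cc(OC)c1C=O | intermediate
6 | 2-[3-bromo-4-(1,3-dioxolan-2-yl)-6-methoxy-2-(triisopropylsilyloxy)phenoxy]-4,6-dimethoxybenzaldehyde | COc1cc(C2OCCO2)c(Br)c(O[Si](C(C)C)(C(C)C)C(C)C)c1Oc1cc(OC)cc(OC)c1C=O | intermediate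
7 | 2-[3-bromo-4-(1,3-dioxolan-2-yl)-6-methoxy-2-(triisopropylsilyloxy)phenoxy]-4,6-dimethoxyphenyl formate | COc1cc(C2OCCO2)c(Br)c(O[Si](C(C)C)(C(C)C)C(C)C)c1Oc1cc(OC)cc(OC)c1OC=O | intermediate (not isolated)
8 | 2-[3-bromo-4-(1,3-dioxolan-2-yl)-6-methoxy-2-(triisopropylsilyloxy)phenoxy]-4,6-dimethoxyphenol | COc1cc(C2OCCO2)c(Br)c(O[Si](C(C)C)(C(C)C)C(C)C)c1Oc1cc(OC)cc(OC)c1O | intermediate
9 | 2-[3-bromo-4-(1,3-dioxolan-2-yl)-6-methoxy-2-(triisopropylsilyloxy)phenoxy]-4,4,6-trimethoxycyclohexa-2,5-dien-1-one | COC1=CC(OC)(OC)C=C(Oc2c(OC)cc(C3OCCO3)c(Br)c2O[Si](C(C)C)(C(C)C)C(C)C)C1=O | intermediate (not isolated)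
10 | 2-[3-bromo-4-(1,3-dioxolan-2-yl)-2-hydroxy-6-methoxyphenoxy]-4,4,6-trimethoxycyclohexa-2,5-dien-1-one (present as its phenoxide) | COC1=CC(OC)(OC)C=C(Oc2c(OC)cc(C3OCCO3)c(Br)c2O)C1=O | intermediate (not isolated)
11 | 9-bromo-8-(1,3-dioxolan-2-yl)-1,1,3,6-tetramethoxy-4a,10a-dihydrodibenzo[b,e][1,4]dioxin-4(1H)-one (two transient sp3 centres, configuration not defined) | COC1=CC(OC)(OC)C2Oc3c(Br)c(C4OCCO4)cc(OC)c3OC2C1=O | intermediate (not isolated)
12 | 9-bromo-8-(1,3-dioxolan-2-yl)-1,3,6-trimethoxydibenzo[b,e][1,4]dioxin-4-ol | COc1cc(OC)c2Oc3c(Br)c(C4OCCO4)cc(OC)c3Oc2c1O | intermediate (not isolated)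
13 | 9-bromo-4-hydroxy-1,3,6-trimethoxydibenzo[b,e][1,4]dioxine-8-carbaldehyde | COc1cc(OC)c2Oc3c(Br)c(C=O)cc(OC)c3Oc2c1O | intermediate
14 | 3,5-dimethoxyphenylboronic acid | COc1cc(OC)cc(B(O)O)c1 | starting material
15 | 9-bromo-4-(3,5-dimethoxyphenoxy)-1,3,6-trimethoxydibenzo[b,e][1,4]dioxine-8-carbaldehyde | COc1cc(OC)c2Oc3c(Br)c(C=O)cc(OC)c3Oc2c1Oc1cc(OC)cc(OC)c1 | intermediate
16 | 9-bromo-4-(3,5-dimethoxyphenoxy)-1,3,6-trimethoxydibenzo[b,e][1,4]dioxin-8-yl formate | COc1cc(OC)c2Oc3c(Br)c(OC=O)cc(OC)c3Oc2c1Oc1cc(OC)cc(OC)c1 | intermediate (not isolated)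
17 | 9-bromo-4-(3,5-dimethoxyphenoxy)-1,3,6-trimethoxydibenzo[b,e][1,4]dioxin-8-ol | COc1cc(OC)c2Oc3c(Br)c(O)cc(OC)c3Oc2c1Oc1cc(OC)cc(OC)c1 | intermediate
18 | 2-{[9-bromo-4-(3,5-dimethoxyphenoxy)-1,3,6-trimethoxydibenzo[b,e][1,4]dioxin-8-yl]oxy}-4,6-dimethoxybenzaldehyde | COc1cc(OC)c2Oc3c(Br)c(Oc4cc(OC)cc(OC)c4C=O)cc(OC)c3Oc2c1Oc1cc(OC)cc(OC)c1 | intermediate
19 | 4-(3,5-dimethoxyphenoxy)-1,3,6,10,12-pentamethoxy[1]benzofuro[3,2-a]oxanthrene-9-carbaldehyde | COc1cc(OC)cc(Oc2c(OC)cc(OC)c3c2Oc2c(OC)cc4oc5c(C=O)c(OC)cc(OC)c5c4c2O3)c1 | intermediate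
20 | 4-(3,5-dimethoxyphenoxy)-1,3,6,10,12-pentamethoxy[1]benzofuro[3,2-a]oxanthren-9-yl formate | COc1cc(OC)cc(Oc2c(OC)cc(OC)c3c2Oc2c(OC)cc4oc5c(OC=O)c(OC)cc(OC)c5c4c2O3)c1 | intermediate (not isolated)
21 | 4-(3,5-dimethoxyphenoxy)-1,3,6,10,12-pentamethoxy[1]benzofuro[3,2-a]oxanthren-9-ol | COc1cc(OC)cc(Oc2c(OC)cc(OC)c3c2Oc2c(OC)cc4oc5c(O)c(OC)cc(OC)c5c4c2O3)c1 | intermediate
22 | 4,9-bis(3,5-dimethoxyphenoxy)-1,3,6,10,12-pentamethoxy[1]benzofuro[3,2-a]oxanthrene (nona-O-methylphlorofucofuroeckol A) | COc1cc(OC)cc(Oc2c(OC)cc(OC)c3c2Oc2c(OC)cc4oc5c(Oc6cc(OC)cc(OC)c6)c(OC)cc(OC)c5c4c2O3)c1 | intermediate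
23 | phlorofucofuroeckol A, 4,9-bis(3,5-dihydroxyphenoxy)[1]benzofuro[3,2-a]oxanthrene-1,3,6,10,12-pentol | Oc1cc(O)cc(Oc2c(O)cc(O)c3c2Oc2c(O)cc4oc5c(Oc6cc(O)cc(O)c6)c(O)cc(O)c5c4c2O3)c1 | target

Total step count: 13 steps.
Longest linear sequence: 13 steps (1 to 23); 4 and 14 are commercial and each is used twice.

Steps most likely to fail

1. Step 6 (Proposed new method). The phenoxide may add reversibly and revert by retro-oxa-Michael reaction before the adduct is trapped. On acidification, water may hydrolyse the ketal instead of methanol being eliminated, which would give the B1/B4 hydroquinone and erase the differentiation of these two oxygens. Monoketal that has not cyclised may react in its phenoxenium mode at B6 and spiro-ketalize. The fallback uses known chemistry only and closes the dioxin by an Ullmann etherification; it sets out from 3 (with 4 as the source of ring B) and comes back at 13. Aldehyde 4 is brominated (NBS, MeCN, rt) between the fluorine and the 4-methoxy group to 3-bromo-2-fluoro-4,6-dimethoxybenzaldehyde F1. SNAr of 3 with F1 under the conditions of step 3 should give the dibromo diaryl ether F2. An intramolecular Ullmann etherification (CuI, N,N-dimethylglycine, Cs2CO3, dioxane, 100 °C) should close the dioxin to the ring B aldehyde F3. Baeyer–Villiger oxidation and methanolysis as in step 5, through the aryl formate F4, should give phenol 12, whose acetal is hydrolysed (1 M HCl, THF) to 13.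

2. Step 3. Substitution at a fluoride that is activated by only one formyl group, itself damped by two methoxy donors, may be slow. At the temperature it then needs, oxidative decay of the electron-rich catechol, a second arylation at C6–O and incomplete Smiles equilibration (hence a mixture of ether regioisomers) can take over. The fallback changes the electrophile and splits the step in two; it sets out from 3 and comes back at 5. Commercial 2,6-difluoro-4-methoxybenzaldehyde, whose second ortho-fluorine adds activation, is used at 60 °C (K2CO3, DMSO) to give the fluoro diaryl ether F5. NaOMe in MeOH–THF at 50 °C then replaces the remaining ortho-fluorine by methoxide and should give 5.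

3. Step 10. Oxidative addition into the C5–Br bond, which is flanked by two oxygens, may be slow, and the ring closure has to bring the C6 oxygen and the D5 methoxy group together in the bay region; protodebromination would then compete and destroy the only handle that defines C5. The fallback makes the C–C bond first and the furan C–O bond second; it sets out from 17 and comes back at 19. 3-Bromo-2-fluoro-4,6-dimethoxybenzaldehyde F6 (from 4 with NBS, the same compound as F1) is borylated (B2pin2, Pd(dppf)Cl2, KOAc, dioxane, 90 °C) to the pinacol boronate F7. Suzuki–Miyaura coupling of F7 with 17 (Pd2(dba)3, SPhos, K3PO4, toluene–water, 100 °C) should give the biaryl F8. In F8 the C4 phenoxide displaces the ortho-formyl-activated fluoride (K2CO3, DMF, 80 °C, intramolecular SNAr) to give 19.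

Further compounds
F1 | step 6 | 3-bromo-2-fluoro-4,6-dimethoxybenzaldehyde | COc1cc(OC)c(Br)c(F)c1C=O
F2 | step 6 | 3-bromo-2-[3-bromo-4-(1,3-dioxolan-2-yl)-2-hydroxy-6-methoxyphenoxy]-4,6-dimethoxybenzaldehyde | COc1cc(C2OCCO2)c(Br)c(O)c1Oc1c(Br)c(OC)cc(OC)c1C=O
F3 | step 6 | 9-bromo-8-(1,3-dioxolan-2-yl)-1,3,6-trimethoxydibenzo[b,e][1,4]dioxine-4-carbaldehyde | COc1cc(OC)c2Oc3c(Br)c(C4OCCO4)cc(OC)c3Oc2c1C=O
F4 | step 6 | 9-bromo-8-(1,3-dioxolan-2-yl)-1,3,6-trimethoxydibenzo[b,e][1,4]dioxin-4-yl formate | COc1cc(OC)c2Oc3c(Br)c(C4OCCO4)cc(OC)c3Oc2c1OC=O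
F5 | step 3 | 2-[3-bromo-4-(1,3-dioxolan-2-yl)-2-hydroxy-6-methoxyphenoxy]-6-fluoro-4-methoxybenzaldehyde | COc1cc(C2OCCO2)c(Br)c(O)c1Oc1cc(OC)cc(F)c1C=O
F6 | step 10 | 3-bromo-2-fluoro-4,6-dimethoxybenzaldehyde | COc1cc(OC)c(Br)c(F)c1C=O
F7 | step 10 | 2-fluoro-4,6-dimethoxy-3-(4,4,5,5-tetramethyl-1,3,2-dioxaborolan-2-yl)benzaldehyde | COc1cc(OC)c(B2OC(C)(C)C(C)(C)O2)c(F)c1C=O
F8 | step 10 | 3-[4-(3,5-dimethoxyphenoxy)-8-hydroxy-1,3,6-trimethoxydibenzo[b,e][1,4]dioxin-9-yl]-2-fluoro-4,6-dimethoxybenzaldehyde | COc1cc(OC)c2Oc3c(-c4c(F)c(C=O)c(OC)cc4OC)c(O)cc(OC)c3Oc2c1Oc1cc(OC)cc(OC)c1
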